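Everything hangs on the C1–C10 bond of ring A. C10, the quaternary ring-fusion carbon, is bonded to C5 and lies one carbon (C1) away from the carbinol carbon C2; if C2 is the vinyl carbon of an enol ether whose oxygen sits on C6, and C5=C10 is an alkene of ring B, the six atoms C1=C2–O–C6–C5=C10 form a Claisen array. One thermal step should then close ring A, create the C2 ketone, set C10 from C6 and leave C5=C6 for later hydration. The precursor is a 2-methylenetetrahydropyran fused to ring B at C5–C6, with quaternary C4, the C10 methyl and a C9 dioxolane in place.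

Key step: step 9

Remarks on the chemistry
- Atoms carry the labdane numbers of the target (ring A: C1–C5, C10; ring B: C5–C10; C19 = CH2OH on C4; C18 = CH3 on C4; C20 = CH3 on C10; C17 = CH3 on C8). α/β refer to the usual drawing with the C10 methyl β.
- C9 is carried at the ketone level as a dioxolane, so it is no stereocentre and every intermediate is a single diastereomer. The dioxolane survives Li/NH3 and one hydrolysis frees the ketone.
- C1–C3 enter together as a propargyl group and the pyran is closed by hydroalkoxylation. An acetic ester arm on C4 would lactonise with the neighbouring C19 hydroxyl (five-membered ring) rather than with O6.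
- Hydride reagents would attack the C2 ketone from the open α face and give the axial 2β-ol, because the β face carries the axial C10 methyl and C19. The 2α-ol is therefore made under thermodynamic control.
- Assumption: 1, 22, 24 and La[N(SiMe3)2]3 are bought.

Step 1
Reactants: 1 1,4-dioxaspiro[4.5]dec-6-en-8-one
Product: 3 6-methyl-1,4-dioxaspiro[4.5]dec-6-en-8-one, via trimethylsilyl enol ether 2 (not isolated)
Conditions: MeMgBr, CuBr·SMe2 (5 mol%), TMSCl, THF, −78 °C; then Pd(OAc)2 (10 mol%), O2 (1 atm), DMSO, 40 °C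
Reagents that add atoms: methylmagnesium bromide, C[Mg]Br; chlorotrimethylsilane, C[Si](C)(C)Cl (silicon only in 2)
Why: Copper-catalysed conjugate addition puts the future C20 methyl on the β-carbon next to the ketal, and Saegusa–Ito oxidation of the trapped silyl enol ether restores the enone regiospecifically.

Step 2
Reactants: 3 6-methyl-1,4-dioxaspiro[4.5]dec-6-en-8-one
Product: 5 7-bromo-6-methyl-1,4-dioxaspiro[4.5]dec-6-en-8-one, via 6,7-dibromo ketone 4 (not isolated)
Conditions: Br2, CH2Cl2, 0 °C; then Et3N, 0 °C → rt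
Reagents that add atoms: bromine, BrBr
Why: Bromine addition to the enone followed by base-induced loss of HBr (E1cB, the tertiary β-bromide leaves) is the standard route to α-bromo enones and needs no nucleophilic attack at the hindered β-carbon.

Step 3
Reactants: 5 7-bromo-6-methyl-1,4-dioxaspiro[4.5]dec-6-en-8-one
Product: 6 (8S)-7-bromo-6-methyl-1,4-dioxaspiro[4.5]dec-6-en-8-ol
Conditions: (R)-Me-CBS oxazaborolidine [(R)-1-methyl-3,3-diphenyltetrahydro-1H,3H-pyrrolo[1,2-c][1,3,2]oxazaborole] (0.2 equiv), BH3·SMe2, THF, −20 °C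
Reagents that add atoms: none
Why: Corey–Bakshi–Shibata reduction, in which the bromoalkene is the large group and CH2 the small one, so the (R)-catalyst should give the (S)-carbinol, the future C6 with its oxygen on the α face.

Step 4
Reactants: 6 (8S)-7-bromo-6-methyl-1,4-dioxaspiro[4.5]dec-6-en-8-ol; 7 methyl 2-bromopropanoate
Product: 9 α-methyl γ-lactone (7a'S)-3',4'-dimethyl-6',7'-dihydro-3'H-spiro[1,3-dioxolane-2,5'-[1]benzofuran]-2'(7a'H)-one as a pair of C4 epimers, via hydroxy ester 8 (not isolated)
Conditions: 7, Zn, TMSCl (cat.), THF, rt (zinc reagent, 3 equiv); Pd(dba)2 (5 mol%), P(t-Bu)3 (5 mol%), THF, 60 °C; then PPTS (cat.), PhMe, 60 °C, non-basic work-up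
Reagents that add atoms: none
Why: Negishi-type coupling of the Reformatsky reagent with the bromoalkene forms C5–C4 (one equivalent of reagent is spent on the hydroxyl) and the γ-hydroxy ester closes to the five-membered lactone; the C4 epimers converge in the next step and the non-basic work-up keeps the alkene at C5=C10.

Step 5
Reactants: 9 α-methyl γ-lactone; 10 3-bromoprop-1-yne
Product: 11 (3'S,7a'S)-3',4'-dimethyl-3'-(prop-2-yn-1-yl)-6',7'-dihydro-3'H-spiro[1,3-dioxolane-2,5'-[1]benzofuran]-2'(7a'H)-one
Conditions: LiN(i-Pr)2, THF, −78 °C; then 10, DMPU, −78 → −30 °C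
Reagents that add atoms: none
Why: α-Alkylation of the lithium dienolate creates quaternary C4, and the bromide should enter on the lactone face that carries H6, away from the ring-B methylene C7 (1,3-induction as in γ-substituted butyrolactone enolates), which places C3 and the methyl as the target needs.

Step 6
Reactants: 11 propargylated γ-lactone
Product: 12 (8S)-7-[(2S)-1-hydroxy-2-methylpent-4-yn-2-yl]-6-methyl-1,4-dioxaspiro[4.5]dec-6-en-8-ol
Conditions: LiAlH4, THF, 0 °C
Reagents that add atoms: none
Why: Hydride reduction opens the lactone to the C19 primary alcohol and the C6 allylic alcohol without touching the alkyne, the dioxolane or either stereocentre.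

Step 7
Reactants: 12 alkynyl diol
Product: 13 (8S)-7-[(2S)-1-{[tert-butyl(dimethyl)silyl]oxy}-2-methylpent-4-yn-2-yl]-6-methyl-1,4-dioxaspiro[4.5]dec-6-en-8-ol
Conditions: TBSCl, imidazole, CH2Cl2, 0 °C
Reagents that add atoms: tert-butyl(chloro)dimethylsilane, CC(C)(C)[Si](C)(C)Cl
Why: Selective silylation of the primary alcohol over the hindered secondary allylic one masks C19, whose free hydroxyl would otherwise add to the alkyne in a five-ring mode in the next step.

Step 8
Reactants: 13 silylated alkynol
Product: 14 fused 2-methylenetetrahydropyran (4'S,8a'S)-4'-({[tert-butyl(dimethyl)silyl]oxy}methyl)-4',5'-dimethyl-2'-methylidene-3',4',8',8a'-tetrahydro-2'H,7'H-spiro[1,3-dioxolane-2,6'-chromene]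
Conditions: La[N(SiMe3)2]3 (5 mol%), PhMe, 90 °C
Reagents that add atoms: none
Why: Lanthanide-catalysed intramolecular hydroalkoxylation of an alkynyl alcohol (6-exo-dig insertion of the alkyne into the La–O bond, then protonolysis) is known to give exocyclic enol ethers, and the basic medium keeps the methylene out of the ring.

Step 9
Reactants: 14 fused 2-methylenetetrahydropyran
Product: 15 2-oxo-5-ene decalin (5'S,8a'S)-5'-({[tert-butyl(dimethyl)silyl]oxy}methyl)-5',8a'-dimethyl-2',3',5',6',8',8a'-hexahydro-7'H-spiro[1,3-dioxolane-2,1'-naphthalen]-7'-one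
Conditions: 2,6-di-tert-butyl-4-methylpyridine (0.2 equiv), degassed mesitylene (0.02 M), base-washed sealed tube, 200 °C
Reagents that add atoms: none
Why: Proposed new method: the six atoms C1=C2–O–C6–C5=C10 should undergo a concerted suprafacial [3,3]-sigmatropic (Claisen) shift in which the C3–C4 bridge between C2 and C5 permits only a boat array shaped like a 2-oxabicyclo[2.2.2]octane, so that O–C6 breaks as C1–C10 forms and the gain of the C2 carbonyl drives the change. The nearest precedents are thermal Claisen rearrangements of 2-methylenetetrahydropyrans whose ring imposes a boat and the degenerate boat Cope rearrangement of 1,4-dimethylenecyclohexane, but a 5-alkylidene-2-methylenetetrahydropyran has not been taken through this ring closure. Ring A closes as a six-membered carbocycle by sigmatropic bonding of the enol ether terminus C1 to the ring-B alkene carbon C10 (both carbons of C5=C10 end up in the new ring, formally 6-endo-trig) while the pyran opens. C10 is the only new stereocentre and is set by C6: because C2 is tied to C5, C1 can only bond to the α face of C10, the face from which the C6–O bond departs, which pushes the methyl to the β face, and C4 is a spectator. The step needs the [3,3] path to outrun migration of the exocyclic double bond into the pyran and heterolysis at allylic C6 (which would open a C1–C6 pathway), and the hindered pyridine base, the non-polar solvent and acid-free glass are chosen to secure this.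

Step 10
Reactants: 15 2-oxo-5-ene decalin
Product: 16 2α-hydroxy-5-ene decalin (19-OTBS, 9,9-ethylenedioxy, 4α-methyl, 10β-methyl)
Conditions: Li, NH3(l), THF, t-BuOH, −78 °C; then NH4Cl
Reagents that add atoms: none
Why: Dissolving-metal reduction of the ketone gives the thermodynamically preferred equatorial 2α-ol, since the axial 2β-ol would be 1,3-diaxial to both the C10 methyl and the C19 arm; the isolated alkene, dioxolane and silyl ether are inert to Li/NH3.

Step 11
Reactants: 16 2α-hydroxy-5-ene decalin
Product: 17 2α,6α-dihydroxy-5α-H trans-decalin (19-OTBS, 9,9-ethylenedioxy)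
Conditions: BH3·THF (excess), THF, 0 °C → rt; then NaOH, H2O2, 0 °C
Reagents that add atoms: hydrogen peroxide, OO
Why: Hydroboration–oxidation, in which borane adds syn from the α face, opposite the axial C10 methyl and C19 arm, with boron on the less substituted C6, setting 5α-H (trans fusion) and 6α-OH.

Step 12
Reactants: 17 2α,6α-diol dioxolane
Product: 18 (4S,4aS,5S,7S,8aS)-4,7-dihydroxy-5-(hydroxymethyl)-5,8a-dimethyloctahydronaphthalen-1(2H)-one (2α,6α,19-triol 9-ketone)
Conditions: 2 M HCl, THF, 45 °C
Reagents that add atoms: water, O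
Why: Acid hydrolysis of the dioxolane (slow next to quaternary C10, hence warm aqueous acid) frees the C9 ketone and removes the TBS ether in the same operation, and the saturated triol has no other acid-sensitive site.

Step 13
Reactants: 18 keto triol
Product: 19 2α,6α,19-tris(triethylsilyloxy) 9-ketone
Conditions: Et3SiCl, imidazole, DMAP (cat.), DMF, rt → 40 °C
Reagents that add atoms: chlorotriethylsilane, CC[Si](Cl)(CC)CC
Why: Exhaustive silylation under conditions that do not enolise the ketone gives base-stable ethers that all fall in one final step.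

Step 14
Reactants: 19 tris(triethylsilyl) ketone
Product: 20 8-methyl 9-ketone (C8 epimers)
Conditions: LiN(i-Pr)2, THF, −78 °C; then MeI, −78 → 0 °C
Reagents that add atoms: iodomethane, CI
Why: Enolate alkylation; the C9 ketone can enolise only towards C8 because C10 is quaternary, so C17 enters regiospecifically and the C8 configuration is irrelevant.

Step 15
Reactants: 20 8-methyl 9-ketone
Product: 21 C8=C9 enol triflate
Conditions: KN(SiMe3)2, THF, −78 → 0 °C; then PhNTf2, −78 °C → rt
Reagents that add atoms: N-phenylbis(trifluoromethanesulfonimide), O=S(=O)(N(c1ccccc1)S(=O)(=O)C(F)(F)F)C(F)(F)F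
Why: O-Sulfonylation of the only possible enolate gives the tetrasubstituted enol triflate, as is routine for 2,2,6-trisubstituted cyclohexanones, and fixes the ring-B alkene at C8=C9.

Step 16
Reactants: 21 enol triflate; 22 tributyl(ethenyl)stannane
Product: 23 9-vinyl 8-ene (C8=C9–C11=C12 diene)
Conditions: Pd(PPh3)4 (5 mol%), LiCl, THF, 65 °C
Reagents that add atoms: none
Why: Stille coupling of the hindered enol triflate with the small vinyl partner forms C9–C11.

Step 17
Reactants: 23 diene; 24 4-bromofuran-2(5H)-one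
Product: 26 2α,6α,19-tris(triethylsilyl) ether of the target, via B-alkyl-9-BBN borane 25 (not isolated)
Conditions: 9-BBN, THF, 0 °C → rt; then 24, PdCl2(dppf) (5 mol%), AsPh3, Cs2CO3, DMF/H2O, rt
Reagents that add atoms: 9-borabicyclo[3.3.1]nonane, B1C2CCCC1CCC2 (boron only in 25)
Why: 9-BBN hydroborates only the monosubstituted vinyl group (boron on C12), and B-alkyl Suzuki–Miyaura coupling with the bromobutenolide forms C12–C13 under mild base that the butenolide tolerates.

Step 18
Reactants: 26 tris(triethylsilyl) ether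
Product: 27 2α,6α,19-trihydroxylabda-8,13-dien-15,16-olide (target)
Conditions: HF·pyridine, pyridine, THF, 0 °C → rt
Reagents that add atoms: none
Why: Fluoride cleavage of the three triethylsilyl ethers under mildly acidic conditions should release the triol and leave the base-sensitive butenolide and the tetrasubstituted alkene intact.

Compound list
1 | 1,4-dioxaspiro[4.5]dec-6-en-8-one | O=C1C=CC2(CC1)OCCO2 | starting material
2 | trimethyl[(6-methyl-1,4-dioxaspiro[4.5]dec-7-en-8-yl)oxy]silane (racemic) | CC1C=C(O[Si](C)(C)C)CCC12OCCO2 | intermediate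
3 | 6-methyl-1,4-dioxaspiro[4.5]dec-6-en-8-one | CC1=CC(=O)CCC12OCCO2 | intermediate
4 | trans-6,7-dibromo-6-methyl-1,4-dioxaspiro[4.5]decan-8-one (racemic) | CC1(Br)C(Br)C(=O)CCC12OCCO2 | intermediate
5 | 7-bromo-6-methyl-1,4-dioxaspiro[4.5]dec-6-en-8-one | CC1=C(Br)C(=O)CCC12OCCO2 | intermediate
6 | (8S)-7-bromo-6-methyl-1,4-dioxaspiro[4.5]dec-6-en-8-ol | O[C@H]1CCC2(OCCO2)C(C)=C1Br | intermediate
7 | methyl 2-bromopropanoate (racemic) | CC(Br)C(=O)OC | starting material
8 | methyl 2-[(8S)-8-hydroxy-6-methyl-1,4-dioxaspiro[4.5]dec-6-en-7-yl]propanoate (C4 epimers) | COC(=O)C(C)C1=C(C)C2(OCCO2)CC[C@@H]1O | intermediate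
9 | (7a'S)-3',4'-dimethyl-6',7'-dihydro-3'H-spiro[1,3-dioxolane-2,5'-[1]benzofuran]-2'(7a'H)-one (γ-lactone C19–O6, C4 epimers) | CC1C(=O)O[C@H]2CCC3(OCCO3)C(C)=C12 | intermediate
10 | 3-bromoprop-1-yne | C#CCBr | starting material
11 | (3'S,7a'S)-3',4'-dimethyl-3'-(prop-2-yn-1-yl)-6',7'-dihydro-3'H-spiro[1,3-dioxolane-2,5'-[1]benzofuran]-2'(7a'H)-one | C#CC[C@]1(C)C(=O)O[C@H]2CCC3(OCCO3)C(C)=C12 | intermediate
12 | (8S)-7-[(2S)-1-hydroxy-2-methylpent-4-yn-2-yl]-6-methyl-1,4-dioxaspiro[4.5]dec-6-en-8-ol | C#CC[C@](C)(CO)C1=C(C)C2(OCCO2)CC[C@@H]1O | intermediate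
13 | (8S)-7-[(2S)-1-{[tert-butyl(dimethyl)silyl]oxy}-2-methylpent-4-yn-2-yl]-6-methyl-1,4-dioxaspiro[4.5]dec-6-en-8-ol | C#CC[C@](C)(CO[Si](C)(C)C(C)(C)C)C1=C(C)C2(OCCO2)CC[C@@H]1O | intermediate
14 | (4'S,8a'S)-4'-({[tert-butyl(dimethyl)silyl]oxy}methyl)-4',5'-dimethyl-2'-methylidene-3',4',8',8a'-tetrahydro-2'H,7'H-spiro[1,3-dioxolane-2,6'-chromene] (pyran O on the α face of C6) | C=C1C[C@](C)(CO[Si](C)(C)C(C)(C)C)C2=C(C)C3(OCCO3)CC[C@@H]2O1 | intermediate
15 | (5'S,8a'S)-5'-({[tert-butyl(dimethyl)silyl]oxy}methyl)-5',8a'-dimethyl-2',3',5',6',8',8a'-hexahydro-7'H-spiro[1,3-dioxolane-2,1'-naphthalen]-7'-one (2-ketone, C5=C6, 10β-methyl) | O=C1C[C@](C)(CO[Si](C)(C)C(C)(C)C)C2=CCCC3(OCCO3)[C@@]2(C)C1 | intermediate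
16 | 2α-hydroxy-5-ene decalin with 19-OTBS, 9,9-ethylenedioxy, 4α- and 10β-methyl | O[C@H]1C[C@](C)(CO[Si](C)(C)C(C)(C)C)C2=CCCC3(OCCO3)[C@@]2(C)C1 | intermediate
17 | 2α,6α-dihydroxy-5α-H trans-decalin with 19-OTBS, 9,9-ethylenedioxy | O[C@H]1C[C@](C)(CO[Si](C)(C)C(C)(C)C)[C@@H]2[C@@H](O)CCC3(OCCO3)[C@@]2(C)C1 | intermediate
18 | (4S,4aS,5S,7S,8aS)-4,7-dihydroxy-5-(hydroxymethyl)-5,8a-dimethyloctahydronaphthalen-1(2H)-one | O[C@H]1C[C@](C)(CO)[C@@H]2[C@@H](O)CCC(=O)[C@@]2(C)C1 | intermediate
19 | 2α,6α,19-tris(triethylsilyl) ether of 18 | CC[Si](CC)(CC)O[C@H]1C[C@](C)(CO[Si](CC)(CC)CC)[C@@H]2[C@@H](O[Si](CC)(CC)CC)CCC(=O)[C@@]2(C)C1 | intermediate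
20 | 8-methyl derivative of 19 (C8 epimers) | CC[Si](CC)(CC)O[C@H]1C[C@](C)(CO[Si](CC)(CC)CC)[C@@H]2[C@@H](O[Si](CC)(CC)CC)CC(C)C(=O)[C@@]2(C)C1 | intermediate
21 | C8=C9 enol trifluoromethanesulfonate of 20 | CC[Si](CC)(CC)O[C@H]1C[C@](C)(CO[Si](CC)(CC)CC)[C@@H]2[C@@H](O[Si](CC)(CC)CC)CC(C)=C(OS(=O)(=O)C(F)(F)F)[C@@]2(C)C1 | intermediate
22 | tributyl(ethenyl)stannane | C=C[Sn](CCCC)(CCCC)CCCC | starting material
23 | 9-ethenyl-8-methyl-8-ene decalin, tris(triethylsilyl) ether | CC[Si](CC)(CC)O[C@H]1C[C@](C)(CO[Si](CC)(CC)CC)[C@@H]2[C@@H](O[Si](CC)(CC)CC)CC(C)=C(C=C)[C@@]2(C)C1 | intermediate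
24 | 4-bromofuran-2(5H)-one | O=C1C=C(Br)CO1 | starting material
25 | C12 9-borabicyclo[3.3.1]nonan-9-yl adduct of 23 | CC[Si](CC)(CC)O[C@H]1C[C@](C)(CO[Si](CC)(CC)CC)[C@@H]2[C@@H](O[Si](CC)(CC)CC)CC(C)=C(CCB3C4CCCC3CCC4)[C@@]2(C)C1 | intermediate
26 | 2α,6α,19-tris(triethylsilyl) ether of 27 | CC[Si](CC)(CC)O[C@H]1C[C@](C)(CO[Si](CC)(CC)CC)[C@@H]2[C@@H](O[Si](CC)(CC)CC)CC(C)=C(CCC3=CC(=O)OC3)[C@@]2(C)C1 | intermediate
27 | 4-{2-[(4S,4aR,5S,7R,8aS)-4,7-dihydroxy-5-(hydroxymethyl)-2,5,8a-trimethyl-3,4,4a,5,6,7,8,8a-octahydronaphthalen-1-yl]ethyl}furan-2(5H)-one | CC1=C(CCC2=CC(=O)OC2)[C@@]2(C)C[C@@H](O)C[C@](C)(CO)[C@@H]2[C@@H](O)C1 | target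

Total step count: 18. Longest linear sequence: 18 steps (1 → 27).

Steps most likely to fail

Step 9 (the proposed new method). The exocyclic double bond may migrate into the pyran before the shift, the allylic C6–O bond may ionise or fragment, or the boat array may not be reached at a useful temperature, so that no C1–C10 bond forms. The fallback makes the same bond by a [2,3] shift and closes ring A with a radical. It sets out from 13: KH and Bu3SnCH2I should give the stannylmethyl ether F1. n-BuLi (2.2 equiv, THF, −78 °C) should then trigger a Still–Wittig rearrangement to the homoallylic alcohol F2, which carries CH2OH on the α face of C10 through the same suprafacial transfer from C6. I2, PPh3 and imidazole in warm toluene should give the neopentyl iodide F3. Bu3SnH and AIBN should close ring A by 6-exo-dig radical cyclisation onto the alkyne to the 2-methylidene decalin F4. Lemieux–Johnson cleavage (OsO4 cat., NaIO4, 2,6-lutidine) of the exocyclic alkene comes back to the route at 15.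

Step 5. The flat dienolate may be attacked on both faces with little discrimination, giving C4 epimers. The fallback replaces ring control by catalyst control. It sets out from 9: NaN(SiMe3)2 and allyl chloroformate should give the allyl dienol carbonate F5. Pd2(dba)3 with trans-N,N'-(cyclohexane-1,2-diyl)bis[2-(diphenylphosphanyl)benzamide] (whichever enantiomer reinforces the ring bias) should effect decarboxylative Tsuji–Trost allylation to the α-allyl lactone F6. OsO4/NaIO4 should cut the allyl group to the aldehyde F7. Seyferth–Gilbert homologation with the Ohira–Bestmann reagent (K2CO3, MeOH) comes back to the route at 11.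

Step 4. Oxidative addition and transmetalation at the tetrasubstituted bromoalkene may be slow, with loss of bromine by protonation instead of coupling. The fallback couples a smaller sp2 partner and adjusts the oxidation level afterwards. It sets out from 6: Suzuki–Miyaura coupling with isopropenylboronic acid pinacol ester (PdCl2(dppf), K3PO4, dioxane/H2O) should give the isopropenyl dienol F8. 9-BBN then NaOH/H2O2 should hydroborate only the 1,1-disubstituted alkene to the diol F9. TEMPO (cat.) and PhI(OAc)2 should oxidise the primary alcohol and the lactol that forms, coming back to the route at 9.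

Further compounds
F1 | step 9 | (tributylstannyl)methyl ether of 13 | C#CC[C@](C)(CO[Si](C)(C)C(C)(C)C)C1=C(C)C2(OCCO2)CC[C@@H]1OC[Sn](CCCC)(CCCC)CCCC
F2 | step 9 | homoallylic alcohol with CH2OH on C10 (α face), C5=C6 alkene and the propargyl arm on C4 | C#CC[C@](C)(CO[Si](C)(C)C(C)(C)C)C1=CCCC2(OCCO2)[C@@]1(C)CO
F3 | step 9 | neopentyl iodide from F2 | C#CC[C@](C)(CO[Si](C)(C)C(C)(C)C)C1=CCCC2(OCCO2)[C@@]1(C)CI
F4 | step 9 | 2-methylidene analogue of 15 | C=C1C[C@](C)(CO[Si](C)(C)C(C)(C)C)C2=CCCC3(OCCO3)[C@@]2(C)C1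
F5 | step 5 | allyl dienol carbonate of 9 | C=CCOC(=O)OC1=C(C)C2=C(C)C3(OCCO3)CC[C@@H]2O1
F6 | step 5 | α-allyl analogue of 11 | C=CC[C@]1(C)C(=O)O[C@H]2CCC3(OCCO3)C(C)=C12
F7 | step 5 | lactone acetaldehyde from F6 | O=CC[C@]1(C)C(=O)O[C@H]2CCC3(OCCO3)C(C)=C12
F8 | step 4 | (8S)-6-methyl-7-(prop-1-en-2-yl)-1,4-dioxaspiro[4.5]dec-6-en-8-ol | CC(=C)C1=C(C)C2(OCCO2)CC[C@@H]1O
F9 | step 4 | (8S)-7-(1-hydroxypropan-2-yl)-6-methyl-1,4-dioxaspiro[4.5]dec-6-en-8-ol (side-chain epimers) | OCC(C)C1=C(C)C2(OCCO2)CC[C@@H]1O
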